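**Retrosynthetic overview**
1. The target is 6-(3-hydroxybenzoyl)-5,7-dihydroxy-8-prenyl-2,2-dimethyl-2H-chromene; the prenyl group is put on last by C-alkylation at C8, the only unsubstituted carbon of ring A.
2. The pyran ring is closed at C2–C3: anodic decarboxylation of an aryloxy-isobutyric acid (CO2H on the future C2) gives a cation that is captured 6-endo by an ortho vinyl group (the future C3=C4).
3. Enabling feature: C2 is a fully substituted carbon bonded to the ring oxygen O1, so a carboxyl group on it is a latent O1-stabilised tertiary cation; C3=C4 is a styrene-type olefin on C4a of ring A, ortho to O1, and its C4 becomes a benzylic cation with hydrogens only on C3.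
4. Precursor: vinyl from CHO (Wittig), CHO by Vilsmeier formylation, O–CMe2–CO2Et by alkylation of the para-OH of (3-hydroxyphenyl)(2,4,6-trihydroxyphenyl)methanone, itself from phloroglucinol and 3-hydroxybenzonitrile (Hoesch).
5. Ring order: rings A and B are bought and joined through the carbonyl first; the pyran ring is the only ring that is made (step 6).

Key step: step 6

Remark: the target has no stereocentre; its only stereo-element, the C3=C4 double bond, is held cis by the pyran ring, so no step has to set configuration.

**Route**

Step 1
Reactants: 1 phloroglucinol; 2 3-hydroxybenzonitrile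
Product: 4 (3-hydroxyphenyl)(2,4,6-trihydroxyphenyl)methanone, via ketiminium chloride 3 (not isolated)
Conditions: ZnCl2 (0.3 equiv), HCl (g), Et2O, 0 °C; then H2O, 100 °C
Reagents that add atoms: water, O; hydrogen chloride, Cl (chloride of 3 only)
Why: Hoesch acylation, in which the HCl/ZnCl2-activated nitrile attacks the very electron-rich phloroglucinol once, the ketiminium chloride 3 separates from ether and cannot be acylated again, and hot water hydrolyses it to the diaryl ketone.

Step 2
Reactants: 4 (3-hydroxyphenyl)(2,4,6-trihydroxyphenyl)methanone; 5 ethyl 2-bromo-2-methylpropanoate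
Product: 6 ethyl 2-[3,5-dihydroxy-4-(3-hydroxybenzoyl)phenoxy]-2-methylpropanoate
Conditions: KHCO3 (1.5 equiv), DMF, 70 °C
Reagents that add atoms: ethyl 2-bromo-2-methylpropanoate (5), CCOC(=O)C(C)(C)Br
Why: Williamson etherification with a tertiary α-bromo ester, a reaction type well established for para-acylphenols; the 4-OH para to the carbonyl is the only unchelated hydroxyl of ring A and, as a vinylogous acid, is expected to be about two pKa units more acidic than the 3'-OH, so hydrogencarbonate should ionise and alkylate it selectively.

Step 3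
Reactants: 6 ethyl 2-[3,5-dihydroxy-4-(3-hydroxybenzoyl)phenoxy]-2-methylpropanoate
Product: 8 ethyl 2-[2-formyl-3,5-dihydroxy-4-(3-hydroxybenzoyl)phenoxy]-2-methylpropanoate, via aryl iminium chloride 7 (not isolated)
Conditions: POCl3 (1.5 equiv), DMF (3 equiv), MeCN, 0 °C to rt; then H2O, 50 °C
Reagents that add atoms: N,N-dimethylformamide, CN(C)C=O (formyl CH; NMe2 of 7); water, O (aldehyde oxygen); phosphoryl chloride, O=P(Cl)(Cl)Cl (chloride of 7 only)
Why: Vilsmeier–Haack formylation, in which the two equivalent ring-A carbons flanked by OH and the ether oxygen are the most nucleophilic positions of the molecule and the first formyl group deactivates ring A against a second one.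

Step 4
Reactants: 8 ethyl 2-[2-formyl-3,5-dihydroxy-4-(3-hydroxybenzoyl)phenoxy]-2-methylpropanoate
Product: 10 2-[2-ethenyl-3,5-dihydroxy-4-(3-hydroxybenzoyl)phenoxy]-2-methylpropanoic acid, via vinyl ester 9 (not isolated)
Conditions: Ph3PCH3Br (4.5 equiv), KOtBu (4.5 equiv), THF, 0 °C to rt; then LiOH, H2O, 50 °C; then 1 M HCl to pH 4, 0 °C
Reagents that add atoms: methyltriphenylphosphonium bromide, C[P+](c1ccccc1)(c1ccccc1)c1ccccc1.[Br-] (CH2); lithium hydroxide, [Li+].[OH-] (O of CO2H)
Why: Wittig methylenation of the aldehyde with excess ylide (three equivalents are used up by the phenols, while the hindered diaryl ketone and the tertiary ester should not be attacked), followed in the same flask by saponification of the ester, so that the sensitive vinylphenol ester is never isolated.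

Step 5
Reactants: 10 2-[2-ethenyl-3,5-dihydroxy-4-(3-hydroxybenzoyl)phenoxy]-2-methylpropanoic acid
Product: 12 2-{3,5-bis(acetyloxy)-4-[3-(acetyloxy)benzoyl]-2-ethenylphenoxy}-2-methylpropanoic acid, via mixed anhydride 11 (not isolated)
Conditions: Ac2O (6 equiv), pyridine, DMAP (0.1 equiv), CH2Cl2, 0 °C to rt; then H2O, THF, rt
Reagents that add atoms: acetic anhydride, CC(=O)OC(C)=O
Why: DMAP-catalysed O-acetylation of the three phenols, needed to raise the oxidation potential of the arenes for step 6; the mixed anhydride 11 formed at the carboxyl group should be cleaved again by water at its unhindered acetyl carbonyl.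

Step 6
Reactants: 12 2-{3,5-bis(acetyloxy)-4-[3-(acetyloxy)benzoyl]-2-ethenylphenoxy}-2-methylpropanoic acid
Product: 14 (5,7-dihydroxy-2,2-dimethyl-2H-chromen-6-yl)(3-hydroxyphenyl)methanone, via chromene triacetate 13 (not isolated)
Conditions: undivided cell, graphite anode, Pt cathode, constant current (about 2.2 F/mol), 2,4,6-collidine (1.2 equiv), n-Bu4NPF6 (0.1 M), CH2Cl2/HFIP 9:1, 3 Å MS, rt; then evaporation, K2CO3 (0.3 equiv), MeOH, rt
Reagents that add atoms: none
Why: Proposed new method: the collidinium carboxylate of 12 is oxidised at the anode by two electrons with loss of CO2 (Hofer–Moest, non-Kolbe pathway) to the tertiary cation on C2, stabilised by the aryl ether oxygen O1 (an aryloxocarbenium ion); the terminal CH2 of the ortho vinyl group attacks it, the resulting C4 benzylic cation (ortho to O1, whose lone pair is free again) loses a proton from C3, and the protons are reduced to H2 at the cathode. The closest known reaction types are the anodic decarboxylation of α-alkoxy and α-aryloxy acids to oxocarbenium ions that are trapped by added nucleophiles (mixed acetals, hindered ethers) and acid-promoted oxocarbenium–styrene (Prins-type) cyclisations; what is new is the intramolecular capture of the electrogenerated cation by an olefin. The pyran ring is closed in the 6-endo-trig mode at the new C2–C3 bond; no stereocentre is formed and the C3=C4 bond is necessarily cis in the ring. The step needs (a) oxidation of the carboxylate before the π systems, secured by the three acetates, which should raise the oxidation potentials of ring A, of the twisted vinyl group and of the product chromene above that of the carboxylate, (b) bond formation at the vinyl terminus only, secured because attack at the internal carbon would give a primary cation and because C8 is still unsubstituted, so no prenyl olefin competes for the cation, and (c) a single olefin isomer, secured because C4 has no β-hydrogen other than those on C3. The buffered, non-acidic medium keeps the vinyl group from being protonated, which is the reason for making the cation electrochemically and not with acid. Methanolysis of the three aryl acetates in the same flask then frees the phenols.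

Step 7
Reactants: 14 (5,7-dihydroxy-2,2-dimethyl-2H-chromen-6-yl)(3-hydroxyphenyl)methanone; 15 prenyl bromide
Product: 16 [5,7-dihydroxy-2,2-dimethyl-8-(3-methylbut-2-en-1-yl)-2H-chromen-6-yl](3-hydroxyphenyl)methanone
Conditions: KOH (10% aq), 0 °C to rt
Reagents that add atoms: prenyl bromide (15), CC(C)=CCBr
Why: C-alkylation of the acylphloroglucinol phenoxide, an ambident, enolate-like nucleophile, at C8, the only unsubstituted carbon of ring A, in a protic medium in which hydrogen bonding to the phenoxide oxygens favours C- over O-alkylation, which is the standard way of putting prenyl groups on benzoylphloroglucinols.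

**Compound list**
1 | phloroglucinol (benzene-1,3,5-triol) | Oc1cc(O)cc(O)c1 | starting material
2 | 3-hydroxybenzonitrile | N#Cc1cccc(O)c1 | starting material
3 | (3-hydroxyphenyl)(2,4,6-trihydroxyphenyl)methaniminium chloride (ketiminium chloride) | [NH2+]=C(c1cccc(O)c1)c1c(O)cc(O)cc1O.[Cl-] | intermediate (not isolated)
4 | (3-hydroxyphenyl)(2,4,6-trihydroxyphenyl)methanone | O=C(c1cccc(O)c1)c1c(O)cc(O)cc1O | intermediate
5 | ethyl 2-bromo-2-methylpropanoate | CCOC(=O)C(C)(C)Br | starting material
6 | ethyl 2-[3,5-dihydroxy-4-(3-hydroxybenzoyl)phenoxy]-2-methylpropanoate | CCOC(=O)C(C)(C)Oc1cc(O)c(C(=O)c2cccc(O)c2)c(O)c1 | intermediate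
7 | N-({2-[(1-ethoxy-2-methyl-1-oxopropan-2-yl)oxy]-4,6-dihydroxy-5-(3-hydroxybenzoyl)phenyl}methylidene)-N-methylmethanaminium chloride (aryl iminium chloride) | CCOC(=O)C(C)(C)Oc1cc(O)c(C(=O)c2cccc(O)c2)c(O)c1C=[N+](C)C.[Cl-] | intermediate (not isolated)
8 | ethyl 2-[2-formyl-3,5-dihydroxy-4-(3-hydroxybenzoyl)phenoxy]-2-methylpropanoate | CCOC(=O)C(C)(C)Oc1cc(O)c(C(=O)c2cccc(O)c2)c(O)c1C=O | intermediate
9 | ethyl 2-[2-ethenyl-3,5-dihydroxy-4-(3-hydroxybenzoyl)phenoxy]-2-methylpropanoate (vinyl ester) | CCOC(=O)C(C)(C)Oc1cc(O)c(C(=O)c2cccc(O)c2)c(O)c1C=C | intermediate (not isolated)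
10 | 2-[2-ethenyl-3,5-dihydroxy-4-(3-hydroxybenzoyl)phenoxy]-2-methylpropanoic acid | OC(=O)C(C)(C)Oc1cc(O)c(C(=O)c2cccc(O)c2)c(O)c1C=C | intermediate
11 | acetic 2-{3,5-bis(acetyloxy)-4-[3-(acetyloxy)benzoyl]-2-ethenylphenoxy}-2-methylpropanoic anhydride (mixed anhydride) | CC(=O)OC(=O)C(C)(C)Oc1cc(OC(C)=O)c(C(=O)c2cccc(OC(C)=O)c2)c(OC(C)=O)c1C=C | intermediate (not isolated)
12 | 2-{3,5-bis(acetyloxy)-4-[3-(acetyloxy)benzoyl]-2-ethenylphenoxy}-2-methylpropanoic acid | OC(=O)C(C)(C)Oc1cc(OC(C)=O)c(C(=O)c2cccc(OC(C)=O)c2)c(OC(C)=O)c1C=C | intermediate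
13 | 6-[3-(acetyloxy)benzoyl]-2,2-dimethyl-2H-chromene-5,7-diyl diacetate (chromene triacetate) | CC(=O)Oc1cccc(c1)C(=O)c1c(OC(C)=O)cc2OC(C)(C)C=Cc2c1OC(C)=O | intermediate (not isolated)
14 | (5,7-dihydroxy-2,2-dimethyl-2H-chromen-6-yl)(3-hydroxyphenyl)methanone | Oc1cccc(c1)C(=O)c1c(O)cc2OC(C)(C)C=Cc2c1O | intermediate
15 | prenyl bromide (1-bromo-3-methylbut-2-ene) | CC(C)=CCBr | starting material
16 | [5,7-dihydroxy-2,2-dimethyl-8-(3-methylbut-2-en-1-yl)-2H-chromen-6-yl](3-hydroxyphenyl)methanone | CC(C)=CCc1c(O)c(C(=O)c2cccc(O)c2)c(O)c2c1OC(C)(C)C=C2 | target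

**Step count and risks**
Total steps: 7. Longest linear sequence: 7 steps (from 1 and 2 to 16).

The three steps most likely to fail:

Step 6 (proposed new method). The electrogenerated C2 cation may lose a methyl proton to collidine, or be captured by carboxylate or HFIP, faster than it cyclises. The C4 cation may be held back by the neighbouring C5 acetate, and the chromene may be oxidised further at the anode near full conversion. The fallback uses known chemistry and closes the pyran ring at O1–C2 instead. It sets out from 4: the acidic 4-OH is etherified selectively with 3-chloro-3-methylbut-1-yne (K2CO3, KI, DMF, 60 °C) to give (3-hydroxyphenyl){2,6-dihydroxy-4-[(2-methylbut-3-yn-2-yl)oxy]phenyl}methanone F1. Heating F1 (xylene, 140 °C) should bring about the aryl propargyl ether Claisen rearrangement, 1,5-hydrogen shift and oxa-6π electrocyclisation. Both ortho carbons are equivalent, so this should give 14 directly, where the route is rejoined before step 7.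

Step 7. O-alkylation of the ring-A phenoxides and of the 3'-phenoxide, double alkylation and hydrolysis of the bromide may outrun C-alkylation at C8. The fallback replaces phenoxide alkylation by cross-coupling. It sets out from 14: electrophilic iodination at C8, the most activated aromatic position (NIS, 1.0 equiv, DMF, −20 °C), gives (5,7-dihydroxy-8-iodo-2,2-dimethyl-2H-chromen-6-yl)(3-hydroxyphenyl)methanone F2. Stille coupling of F2 with tributyl(3-methylbut-2-en-1-yl)stannane (Pd(PPh3)4, DMF, 80 °C) should then form the C8–CH2 bond and arrive at 16.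

Step 4. Once the three phenols are deprotonated, the formyl group is part of a vinylogous carboxylate and addition of the ylide may fail; the free vinylphenol may also oligomerise during acidification. The fallback avoids formylation and olefination altogether. It sets out from 6: mono-iodination of ring A (NIS, 1.0 equiv, MeCN, 0 °C) gives ethyl 2-[3,5-dihydroxy-4-(3-hydroxybenzoyl)-2-iodophenoxy]-2-methylpropanoate F3. Suzuki–Miyaura vinylation of F3 (potassium vinyltrifluoroborate, PdCl2(dppf), Cs2CO3, THF/H2O, 70 °C) should give vinyl ester 9, which is saponified as in the second half of step 4 to 10.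

Further compounds
F1 | step 6 | (3-hydroxyphenyl){2,6-dihydroxy-4-[(2-methylbut-3-yn-2-yl)oxy]phenyl}methanone | C#CC(C)(C)Oc1cc(O)c(C(=O)c2cccc(O)c2)c(O)c1
F2 | step 7 | (5,7-dihydroxy-8-iodo-2,2-dimethyl-2H-chromen-6-yl)(3-hydroxyphenyl)methanone | Oc1cccc(c1)C(=O)c1c(O)c(I)c2OC(C)(C)C=Cc2c1O
F3 | step 4 | ethyl 2-[3,5-dihydroxy-4-(3-hydroxybenzoyl)-2-iodophenoxy]-2-methylpropanoate | CCOC(=O)C(C)(C)Oc1cc(O)c(C(=O)c2cccc(O)c2)c(O)c1I
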